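All runs are simulated from invented constants, noise included.

Millimolar of target per minute, per millimolar of substrate and per millimolar of reagent, is the unit I read these flasks in, since a plain bimolecular step gives one value of it at any substrate level.

| flask | substrate | reagent | free catalyst | time |
|---|---|---|---|---|
| Wednesday's | 100 mM | 300 mM | 5.00 mM |  |
| Tuesday's | 40.0 mM | 240 mM | 5.00 mM |  |
| Monday's | 100 mM | 300 mM | 15.0 mM |  |
| Saturday's | 100 mM | 150 mM | 5.00 mM |  |
| Friday's | 100 mM | 150 mM | 15.0 mM | 14 min |

| Wednesday's run: time / min | Wednesday's run: [target] / mM | Tuesday's run: time / min | Tuesday's run: [target] / mM | Monday's run: time / min | Monday's run: [target] / mM | Saturday's run: time / min | Saturday's run: [target] / mM |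
|---|---|---|---|---|---|---|---|
| 1.8 | 16.1 | 1.8 | 6.4 | 1.8 | 37.4 | 1.8 | 8.1 |
| 3.5 | 28.2 | 3.5 | 10.7 | 3.5 | 56.0 | 3.5 | 14.8 |
| 5.2 | 37.4 | 5.2 | 14.1 | 5.2 | 68.4 | 5.2 | 20.4 |
| 7.0 | 45.4 | 7.0 | 17.4 | 7.0 | 76.0 | 7.0 | 25.4 |
| 8.8 | 52.1 | 8.8 | 19.9 | 8.8 | 80.8 | 8.8 | 29.9 |
| 10 | 55.9 | 10 | 21.4 | 10 | 82.7 | 10 | 32.9 |
| 12 | 61.5 | 12 | 23.5 | 12 | 86.7 | 12 | 36.6 |
| 14 | 66.5 | 14 | 25.4 | 14 | 88.8 | 14 | 39.3 |

(standard deviation of a reading: 0.3 mM)

1. reaction order in [free catalyst] at the outset, round the charge of the Wednesday's run, defined at two percent of the substrate turned into target
2. reaction order in [substrate] at the outset, round the charge of the Wednesday's run, defined at two percent of the substrate turned into target (one fixed amount of target, the same in the runs compared)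
3. the Tuesday's run starts with 60.0 mM less of substrate and of reagent than the Wednesday's run, and with no target. Compared where both hold the same amount of substrate, once fifteen percent of what the Tuesday's run was charged with has turned into target, is the Tuesday's run faster, slower or alike (within a tenth)?
4. target in the Friday's run at 14 min, as a share of the substrate charged

- Overall: substrate + reagent -> target, with free catalyst as catalyst.
- Constant volume, constant temperature.
- A reading of a species includes what of it is bound.
- "The second partner" is reagent.
- An order is taken over about fifteen percent of the charge, up and down.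

Step 1. Saturday's run, charged with half of the reagent of Wednesday's run, shows 0.503 of Wednesday's target at the first reading, so I take the rate as proportional to reagent.

Step 2. In my unit, Tuesday's first reading against the charge stands at 1.24 times Wednesday's. My objection is that the charge no longer stands during that interval, so I take substrate and reagent halfway through it, and the ratio becomes 1.22, which is still not one.

Step 3. I suppose that part of the catalyst sits as a catalyst-substrate complex, quickly balanced with free catalyst, and that reagent attacks this complex. The rate then goes as substrate/(h + substrate), where h, the Michaelis constant, is the substrate level that binds half the catalyst. My unit then goes as 1/(h + substrate), and the ratio above gives h = 209 mM.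

Step 4. The doubt is scatter, which is 4.69% of Tuesday's first reading, and h hangs on a small difference. The second readings give a ratio of 1.15 and h = 316 mM, so I commit to their mean, 262 mM, as a rough reading.

Step 5. Wednesday's run at the defining point holds 98.0 mM of substrate, and h/(h + substrate) there is 0.728. This is the free share, the fraction of the catalyst not bound to substrate. It is also the order in substrate, since a little more substrate can only bind catalyst that is still free, so my order is that same number.

Step 6. At the comparison point both runs hold 34.0 mM of substrate and equal reagent, so the free share is 0.885 in both. Tuesday's mean rate up to its second reading is 3.06 mM min⁻¹, and Wednesday's slope between its last two readings is 2.50 mM min⁻¹, a ratio of 1.22. That slope carries 8.49% of scatter, which is less than the gap, so I say Tuesday's run is faster. Tuesday's run gets there within 3.5 min and Wednesday's only after 12 min, so I read the gap as catalyst lost with age.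

The forecast, which reads “partial substrate saturation” in these runs, gives 0.96 (0.85 to 1.05) for catalyst, 0.67 (0.5 to 0.85) for substrate, which is lower than my 0.728, faster for Tuesday, and 61% (57% to 65%) for Friday.

The flask gives 0.99 for catalyst, 0.72 for substrate, beside my free share of 0.728, faster for Tuesday, and 62.8% for Friday.

    free catalyst + substrate ⇌ catalyst-substrate complex, settled at all times (4.530 L mol⁻¹)
    catalyst-substrate complex + reagent → target + free catalyst (21.30 L mol⁻¹ min⁻¹)
    2 free catalyst → 2 spent catalyst (7.080 L mol⁻¹ min⁻¹)

The binding constant of the scheme makes h 221 mM. Where Tuesday's and Wednesday's runs hold the same substrate, the rate ratio is 1.5, with a free share of 0.867 in both. Friday's run holds 37.2 mM of substrate at 14 min, which puts its free share at 0.856.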